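**Retrosynthetic overview** (ring numbered as in cyclopent-2-en-1-one: C1 = C=O, C2=C3, C4 = CHOH, C5 = quaternary carbinol, C1′ = side-chain carbinol)
1. Target ← removal of a PMB ether at C4–O and a silyl ether at C5–O, Saegusa–Ito dehydrogenation (C2=C3) and silyl-to-acetate exchange at C1′–O ← a 2-hydroxycyclopentanone carrying the C4 ether and the complete C5 side chain.
2. Key disconnection: ring bonds C3–C4 and C1–C5, made together by a primary-amine/N-heterocyclic-carbene Michael–crossed-benzoin (3+2) annulation of acrolein (C1–C3) with an acyclic α,α′-dioxygenated ketone (C4, C5 and the side chain).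
3. Enabling feature: the tertiary α-ketol of the five-membered ring, C1(=O)–C5(OH) (benzoin retron), whose oxygen-bearing C4 is α to the latent C5 ketone and tied to C1 through C2–C3 (Michael retron); the saturated ring is a 1,5-keto aldehyde folded onto itself.
4. Acyclic ketone ← Weinreb amide of (S)-2-silyloxyhexadecanoic acid + PMB-oxymethyllithium; C1′ stereocentre ← Evans hydroxylation of an N-palmitoyl oxazolidinone.
5. Ring order: the single carbocycle is formed once, in the key step.

Key step: step 7

Remark: tributyl(iodomethyl)stannane, the cinchona primary amine and the triazolium salt are taken as purchasable; PMB = (4-methoxyphenyl)methyl. Which antipode of each chiral catalyst gives the needed sense cannot be predicted with confidence and would be settled with the antipodal triazolium salt and the quinidine-derived amine.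

Step 1
Reactants: 1 hexadecanoyl chloride; 2 (4S)-4-benzyl-1,3-oxazolidin-2-one
Product: 3 (4S)-4-benzyl-3-hexadecanoyl-1,3-oxazolidin-2-one
Conditions: Et3N, DMAP (cat.), CH2Cl2, 0 °C → rt
Reagents that add atoms: none
Why: DMAP-catalysed N-acylation of the oxazolidinone by the acid chloride (attachment of the Evans auxiliary) is a standard acyl substitution and creates no stereocentre.

Step 2
Reactants: 3 (4S)-4-benzyl-3-hexadecanoyl-1,3-oxazolidin-2-one
Product: 5 (4S)-4-benzyl-3-[(2S)-2-hydroxyhexadecanoyl]-1,3-oxazolidin-2-one, via sodium (Z)-enolate 4 (not isolated)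
Conditions: NaN(SiMe3)2, THF, −78 °C; then 2-(phenylsulfonyl)-3-phenyloxaziridine, −78 °C; AcOH quench
Reagents that add atoms: 2-(phenylsulfonyl)-3-phenyloxaziridine (Davis oxaziridine), O=S(=O)(c1ccccc1)N1OC1c1ccccc1
Why: Evans asymmetric enolate hydroxylation: the chelated sodium (Z)-enolate 4 is oxidized on the face away from the benzyl group, which sets the (S)-carbinol centre (future C1′).

Step 3
Reactants: 5 (4S)-4-benzyl-3-[(2S)-2-hydroxyhexadecanoyl]-1,3-oxazolidin-2-one
Product: 6 (2S)-2-hydroxy-N-methoxy-N-methylhexadecanamide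
Conditions: MeNHOMe, AlMe3, CH2Cl2, −10 °C → rt; aqueous Rochelle salt work-up
Reagents that add atoms: N,O-dimethylhydroxylamine, CNOC
Why: Weinreb transamidation of the N-acyloxazolidinone by the aluminium amide, directed to the exocyclic carbonyl by the aluminium alkoxide of the free α-hydroxyl, releases the auxiliary without enolizing the stereocentre.

Step 4
Reactants: 6 (2S)-2-hydroxy-N-methoxy-N-methylhexadecanamide
Product: 7 (2S)-N-methoxy-N-methyl-2-(triethylsilyloxy)hexadecanamide
Conditions: TESCl, imidazole, DMF, 0 °C → rt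
Reagents that add atoms: chlorotriethylsilane, CC[Si](Cl)(CC)CC
Why: Routine silyl ether formation masks the secondary alcohol for the organolithium step and the annulation and affects no stereocentre.

Step 5
Reactants: 8 (4-methoxyphenyl)methanol; 9 tributyl(iodomethyl)stannane
Product: 11 tributyl{[(4-methoxyphenyl)methoxy]methyl}stannane, via sodium (4-methoxyphenyl)methanolate 10 (not isolated)
Conditions: NaH, THF, 0 °C; then 9, THF–DMF, 0 °C → rt
Reagents that add atoms: none
Why: Williamson ether synthesis of the sodium alkoxide with the primary iodomethylstannane is the standard preparation of an alkoxymethylstannane.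

Step 6
Reactants: 11 tributyl{[(4-methoxyphenyl)methoxy]methyl}stannane; 7 (2S)-N-methoxy-N-methyl-2-(triethylsilyloxy)hexadecanamide
Product: 13 (3S)-1-[(4-methoxyphenyl)methoxy]-3-(triethylsilyloxy)heptadecan-2-one, via PMB-oxymethyllithium 12 (not isolated)
Conditions: 11, n-BuLi, THF, −78 °C; then 7, −78 °C; AcOH/THF quench, then water
Reagents that add atoms: none
Why: Tin–lithium exchange gives the α-alkoxymethyllithium, which adds once to the Weinreb amide through the stable chelated tetrahedral intermediate (Weinreb ketone synthesis), and at −78 °C the α-silyloxy stereocentre should not be deprotonated.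

Step 7
Reactants: 13 (3S)-1-[(4-methoxyphenyl)methoxy]-3-(triethylsilyloxy)heptadecan-2-one; 14 acrolein (prop-2-enal)
Product: 16 (2R,3S)-2-hydroxy-3-[(4-methoxyphenyl)methoxy]-2-[(1S)-1-(triethylsilyloxy)pentadecyl]cyclopentan-1-one, via keto aldehyde 15 (not isolated)
Conditions: 14 (1.5 equiv, slow addition), (8α,9S)-6′-methoxycinchonan-9-amine (9-amino-9-deoxy-epi-quinine, 20 mol %), (5aS,10bR)-2-(pentafluorophenyl)-5a,10b-dihydro-4H,6H-indeno[2,1-b][1,2,4]triazolo[4,3-d][1,4]oxazin-2-ium tetrafluoroborate (10 mol %), NaOAc (20 mol %), CHCl3, 23 °C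
Reagents that add atoms: none
Why: Proposed new method: the primary amine condenses with ketone 13 and tautomerizes to the less substituted enamine on the CH2OPMB side, which adds to acrolein to give δ-keto aldehyde 15 (ring bond C3–C4); the triazolylidene freed by NaOAc then adds to the aldehyde, and the resulting Breslow intermediate attacks the ketone carbonyl (ring bond C1–C5), expelling the carbene and leaving the tertiary α-ketol with every atom of both partners retained. The closest known reaction types are the secondary-amine/N-heterocyclic-carbene Michael–crossed-benzoin cascades of enals with 1,3-dicarbonyl donors, their enamine/carbene variants with aldehyde donors, and amine-catalysed Michael additions of O-protected hydroxyacetones; what is new is an α-alkoxy ketone acting as enamine donor toward acrolein in the same flask as the carbene. The only ring formed is the cyclopentanone, closed 5-exo-trig by the acyl-anion equivalent C1 onto the exocyclic C5 carbonyl. C4 is set in the Michael step by the chiral amine (enamine face) and stays correctable by imine/enamine epimerization until the ring closes; C5 is set in the benzoin step by the chiral triazolylidene together with the ring itself, because the compact five-membered transition state should keep the branched C5 side chain trans to the C4 ether and so give the cis C4–O/C5–O relationship. The step needs regioselective enamine formation away from C1′ (secured by the branching and the bulky silyl ether there, which also protects the C1′ configuration) and carbinol-face selectivity at C5 against a possible polar Felkin–Anh bias of the α-silyloxy centre (to be secured by catalyst control relayed through the enamine-set C4 centre).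

Step 8
Reactants: 16 (2R,3S)-2-hydroxy-3-[(4-methoxyphenyl)methoxy]-2-[(1S)-1-(triethylsilyloxy)pentadecyl]cyclopentan-1-one
Product: 17 (2S,3S)-2-hydroxy-2-[(1S)-1-hydroxypentadecyl]-3-[(4-methoxyphenyl)methoxy]cyclopentan-1-one (same spatial arrangement; the C2 descriptor changes by priority only)
Conditions: HF·pyridine, pyridine, THF, 0 °C → rt
Reagents that add atoms: none
Why: Fluoride-mediated cleavage of the triethylsilyl ether should leave the PMB ether and the α-ketol untouched and involves no stereocentre.

Step 9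
Reactants: 17 (2S,3S)-2-hydroxy-2-[(1S)-1-hydroxypentadecyl]-3-[(4-methoxyphenyl)methoxy]cyclopentan-1-one
Product: 18 (1S)-1-{(1R,2S)-1-hydroxy-2-[(4-methoxyphenyl)methoxy]-5-oxocyclopentyl}pentadecyl acetate
Conditions: Ac2O, pyridine, DMAP (cat.), CH2Cl2, 0 °C → rt
Reagents that add atoms: acetic anhydride, CC(=O)OC(C)=O
Why: DMAP-catalysed acetylation distinguishes the secondary side-chain alcohol from the unreactive tertiary ring hydroxyl and places the acetate of the target.

Step 10
Reactants: 18 (1S)-1-{(1R,2S)-1-hydroxy-2-[(4-methoxyphenyl)methoxy]-5-oxocyclopentyl}pentadecyl acetate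
Product: 19 (1S)-1-{(1R,5S)-5-[(4-methoxyphenyl)methoxy]-1,2-bis(trimethylsilyloxy)cyclopent-2-en-1-yl}pentadecyl acetate
Conditions: TMSOTf, Et3N, CH2Cl2, 0 °C
Reagents that add atoms: trimethylsilyl trifluoromethanesulfonate, C[Si](C)(C)OS(=O)(=O)C(F)(F)F
Why: Soft enolization with TMSOTf–Et3N can enolize the ketone only toward C2 (C5 is quaternary) and also caps the tertiary hydroxyl, giving the silyl enol ether needed for the Saegusa–Ito oxidation.

Step 11
Reactants: 19 (1S)-1-{(1R,5S)-5-[(4-methoxyphenyl)methoxy]-1,2-bis(trimethylsilyloxy)cyclopent-2-en-1-yl}pentadecyl acetate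
Product: 20 (1S)-1-{(1S,5S)-5-[(4-methoxyphenyl)methoxy]-2-oxo-1-(trimethylsilyloxy)cyclopent-3-en-1-yl}pentadecyl acetate (same spatial arrangement; descriptor at the quaternary carbon changes by priority only)
Conditions: Pd(OAc)2 (1.1 equiv), MeCN, rt
Reagents that add atoms: none
Why: Saegusa–Ito oxidation: the palladium enolate formed from the silyl enol ether undergoes β-hydride elimination toward C3, giving the C2=C3 enone and palladium metal (zerovalent).

Step 12
Reactants: 20 (1S)-1-{(1S,5S)-5-[(4-methoxyphenyl)methoxy]-2-oxo-1-(trimethylsilyloxy)cyclopent-3-en-1-yl}pentadecyl acetate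
Product: 22 (1S)-1-[(1R,5S)-1,5-dihydroxy-2-oxocyclopent-3-en-1-yl]pentadecyl acetate, via silyl ether alcohol 21 (not isolated)
Conditions: DDQ, CH2Cl2–pH 7 phosphate buffer (10:1), 0 °C; then 1 M aq. HCl, THF, 0 °C
Reagents that add atoms: none
Why: Oxidative cleavage of the PMB ether by DDQ (the neighbouring tertiary oxygen is still silylated, so no anisylidene acetal can form) followed by mild acid hydrolysis of the tertiary trimethylsilyl ether should release the target without touching the acetate or any stereocentre.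

**Compound list**
1 | hexadecanoyl chloride | CCCCCCCCCCCCCCCC(=O)Cl | starting material
2 | (4S)-4-benzyl-1,3-oxazolidin-2-one | O=C1N[C@@H](Cc2ccccc2)CO1 | starting material
3 | (4S)-4-benzyl-3-hexadecanoyl-1,3-oxazolidin-2-one | CCCCCCCCCCCCCCCC(=O)N1[C@@H](Cc2ccccc2)COC1=O | intermediate
4 | sodium (1Z)-1-[(4S)-4-benzyl-2-oxo-1,3-oxazolidin-3-yl]hexadec-1-en-1-olate | CCCCCCCCCCCCCC/C=C(\[O-])N1[C@@H](Cc2ccccc2)COC1=O.[Na+] | intermediate
5 | (4S)-4-benzyl-3-[(2S)-2-hydroxyhexadecanoyl]-1,3-oxazolidin-2-one | CCCCCCCCCCCCCC[C@H](O)C(=O)N1[C@@H](Cc2ccccc2)COC1=O | intermediate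
6 | (2S)-2-hydroxy-N-methoxy-N-methylhexadecanamide | CCCCCCCCCCCCCC[C@H](O)C(=O)N(C)OC | intermediate
7 | (2S)-N-methoxy-N-methyl-2-(triethylsilyloxy)hexadecanamide | CCCCCCCCCCCCCC[C@H](O[Si](CC)(CC)CC)C(=O)N(C)OC | intermediate
8 | (4-methoxyphenyl)methanol | COc1ccc(CO)cc1 | starting material
9 | tributyl(iodomethyl)stannane | CCCC[Sn](CCCC)(CCCC)CI | starting material
10 | sodium (4-methoxyphenyl)methanolate | COc1ccc(C[O-])cc1.[Na+] | intermediate
11 | tributyl{[(4-methoxyphenyl)methoxy]methyl}stannane | CCCC[Sn](CCCC)(CCCC)COCc1ccc(OC)cc1 | intermediate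
12 | {[(4-methoxyphenyl)methoxy]methyl}lithium | [Li]COCc1ccc(OC)cc1 | intermediate
13 | (3S)-1-[(4-methoxyphenyl)methoxy]-3-(triethylsilyloxy)heptadecan-2-one | CCCCCCCCCCCCCC[C@H](O[Si](CC)(CC)CC)C(=O)COCc1ccc(OC)cc1 | intermediate
14 | acrolein (prop-2-enal) | C=CC=O | starting material
15 | (4S,6S)-4-[(4-methoxyphenyl)methoxy]-5-oxo-6-(triethylsilyloxy)icosanal | CCCCCCCCCCCCCC[C@H](O[Si](CC)(CC)CC)C(=O)[C@H](CCC=O)OCc1ccc(OC)cc1 | intermediate
16 | (2R,3S)-2-hydroxy-3-[(4-methoxyphenyl)methoxy]-2-[(1S)-1-(triethylsilyloxy)pentadecyl]cyclopentan-1-one | CCCCCCCCCCCCCC[C@H](O[Si](CC)(CC)CC)[C@@]1(O)C(=O)CC[C@@H]1OCc1ccc(OC)cc1 | intermediate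
17 | (2S,3S)-2-hydroxy-2-[(1S)-1-hydroxypentadecyl]-3-[(4-methoxyphenyl)methoxy]cyclopentan-1-one | CCCCCCCCCCCCCC[C@H](O)[C@@]1(O)C(=O)CC[C@@H]1OCc1ccc(OC)cc1 | intermediate
18 | (1S)-1-{(1R,2S)-1-hydroxy-2-[(4-methoxyphenyl)methoxy]-5-oxocyclopentyl}pentadecyl acetate | CCCCCCCCCCCCCC[C@H](OC(C)=O)[C@@]1(O)C(=O)CC[C@@H]1OCc1ccc(OC)cc1 | intermediate
19 | (1S)-1-{(1R,5S)-5-[(4-methoxyphenyl)methoxy]-1,2-bis(trimethylsilyloxy)cyclopent-2-en-1-yl}pentadecyl acetate | CCCCCCCCCCCCCC[C@H](OC(C)=O)[C@@]1(O[Si](C)(C)C)C(O[Si](C)(C)C)=CC[C@@H]1OCc1ccc(OC)cc1 | intermediate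
20 | (1S)-1-{(1S,5S)-5-[(4-methoxyphenyl)methoxy]-2-oxo-1-(trimethylsilyloxy)cyclopent-3-en-1-yl}pentadecyl acetate | CCCCCCCCCCCCCC[C@H](OC(C)=O)[C@@]1(O[Si](C)(C)C)C(=O)C=C[C@@H]1OCc1ccc(OC)cc1 | intermediate
21 | (1S)-1-[(1R,5S)-5-hydroxy-2-oxo-1-(trimethylsilyloxy)cyclopent-3-en-1-yl]pentadecyl acetate | CCCCCCCCCCCCCC[C@H](OC(C)=O)[C@@]1(O[Si](C)(C)C)C(=O)C=C[C@@H]1O | intermediate
22 | (1S)-1-[(1R,5S)-1,5-dihydroxy-2-oxocyclopent-3-en-1-yl]pentadecyl acetate, i.e. (4S,5R)-5-[(1S)-1-acetoxypentadecyl]-4,5-dihydroxycyclopent-2-en-1-one | CCCCCCCCCCCCCC[C@H](OC(C)=O)[C@@]1(O)C(=O)C=C[C@@H]1O | target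

Total step count: 12. Longest linear sequence: 11 steps (steps 1–4 and 6–12; step 5 is a one-step branch).

**Steps most likely to fail**

1. Step 7. The enamine Michael addition may stall (amine tied up by acrolein, acrolein oligomerization, carbene–acrolein homoenolate pathways). Facial selection at the carbinol carbon may also be poor if the substrate bias of the α-silyloxy centre opposes the catalyst. Fallback, from 13 back to 16, by known stepwise chemistry: 13 is condensed with 1-amino-2-(methoxymethyl)pyrrolidine (RAMP or SAMP, the enantiomer that leads to the 5S centre of F2) to the hydrazone F1. LDA (THF, −78 °C) deprotonates the CH2OPMB side, and 4-bromobut-1-ene alkylates the azaenolate under auxiliary control to the butenyl hydrazone F2. Ozonolysis (O3, CH2Cl2, −78 °C, stopped at the first excess; PPh3) cleaves both the hydrazone and the terminal alkene and gives keto aldehyde 15, now isolated. A separate intramolecular crossed benzoin reaction of 15 (the same triazolium salt, Et3N, CH2Cl2), a well-precedented closure of δ-keto aldehydes, then gives 16.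

2. Step 12. Oxidative debenzylation on the finished enone may over-oxidize the liberated allylic alcohol, the silyl ether may be lost early so that an anisylidene acetal forms, or the acetyl group may migrate during the acid stage. Fallback, from 18 back to 22, moving the debenzylation to the robust saturated stage and ending with a mild global desilylation: 18 is treated with DDQ in wet CH2Cl2, followed by AcOH–THF–water to hydrolyse any anisylidene acetal, giving the cis-diol acetate F4. TMSOTf/Et3N in excess converts it into the tris-silylated enol ether F5, Pd(OAc)2 in MeCN gives the bis(trimethylsilyl) enone F6, and HF·pyridine (or citric acid in MeOH) releases 22.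

3. Step 11. Palladium-mediated dehydrogenation next to the fully substituted, oxygenated carbon may be slow, with competing hydrolysis of the silyl enol ether back to the ketone. Fallback, from 19 back to 20, by selenoxide elimination instead of palladium: 19 is selenenylated with PhSeCl (CH2Cl2, −78 °C) to the α-phenylselanyl ketone F3. Oxidation with H2O2/pyridine (CH2Cl2, 0 °C) triggers syn-elimination of the selenoxide, which can only use the C3 hydrogens, giving 20.

Further compounds
F1 | step 7 | RAMP or SAMP hydrazone of 13: (3S)-1-[(4-methoxyphenyl)methoxy]-3-(triethylsilyloxy)heptadecan-2-one N-[2-(methoxymethyl)pyrrolidin-1-yl]imine (the SMILES of F1 and F2 omit the configuration of the auxiliary) | CCCCCCCCCCCCCC[C@H](O[Si](CC)(CC)CC)C(=NN1CCCC1COC)COCc1ccc(OC)cc1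
F2 | step 7 | RAMP or SAMP hydrazone of (5S,7S)-5-[(4-methoxyphenyl)methoxy]-7-(triethylsilyloxy)henicos-1-en-6-one | CCCCCCCCCCCCCC[C@H](O[Si](CC)(CC)CC)C(=NN1CCCC1COC)[C@H](CCC=C)OCc1ccc(OC)cc1
F3 | step 11 | (1S)-1-{(1R,2S)-2-[(4-methoxyphenyl)methoxy]-5-oxo-4-(phenylselanyl)-1-(trimethylsilyloxy)cyclopentyl}pentadecyl acetate (both epimers at the selenium-bearing carbon) | CCCCCCCCCCCCCC[C@H](OC(C)=O)[C@@]1(O[Si](C)(C)C)C(=O)C([Se]c2ccccc2)C[C@@H]1OCc1ccc(OC)cc1
F4 | step 12 | (1S)-1-[(1R,2S)-1,2-dihydroxy-5-oxocyclopentyl]pentadecyl acetate | CCCCCCCCCCCCCC[C@H](OC(C)=O)[C@@]1(O)C(=O)CC[C@@H]1O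
F5 | step 12 | (1S)-1-[(1S,5S)-1,2,5-tris(trimethylsilyloxy)cyclopent-2-en-1-yl]pentadecyl acetate | CCCCCCCCCCCCCC[C@H](OC(C)=O)[C@@]1(O[Si](C)(C)C)C(O[Si](C)(C)C)=CC[C@@H]1O[Si](C)(C)C
F6 | step 12 | (1S)-1-[(1S,5S)-2-oxo-1,5-bis(trimethylsilyloxy)cyclopent-3-en-1-yl]pentadecyl acetate | CCCCCCCCCCCCCC[C@H](OC(C)=O)[C@@]1(O[Si](C)(C)C)C(=O)C=C[C@@H]1O[Si](C)(C)C
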